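**Retrosynthetic overview**
1. The target is read as (1R,2R,3S): C1 (benzylic, acylated) and C2 (methyl) are anti, C2 and C3 (free OH) are syn, and C1–O and C3–O are 1,3-anti. No ring is formed; both arenes are bought as their aldehydes.
2. Last disconnection: the C1–O acyl bond and the C3–H bond are cut together (Evans–Tishchenko). This gives the anti β-hydroxy methyl ketone and 3,4-dimethoxybenzaldehyde.
3. C3–C4: the methyl ketone comes from a Weinreb amide and MeMgBr, with the benzylic OH masked as a TES ether for that step only.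
4. Key C1–C2 bond: an auxiliary-controlled intermolecular anti-aldol of an N-propionyl oxazolidinone with 3,4,5-trimethoxybenzaldehyde.
5. The N-propionyl imide comes from (R)-4-benzyloxazolidin-2-one and propionyl chloride.

Assumption: labels C1–C4 refer to the butyl chain of the target (C1 benzylic), and the five starting materials are taken as cheap commercial chemicals.

**Route**

Step 1
Reactants: 1 (R)-4-benzyloxazolidin-2-one; 2 propionyl chloride
Product: 4 (R)-4-benzyl-3-propionyloxazolidin-2-one, via lithium oxazolidinonide 3 (not isolated)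
Conditions: n-BuLi (1.05 equiv), THF, −78 °C; then 2 (1.1 equiv), −78 → 0 °C
Reagents that add atoms: propionyl chloride 2, CCC(=O)Cl; n-butyllithium, [Li]CCCC (its lithium stays only in 3)
Why: N-acylation of the lithiated Evans auxiliary 3 with an acid chloride is fast and clean at low temperature and leaves the C4 stereocenter of the auxiliary untouched.

Step 2
Reactants: 4 (R)-4-benzyl-3-propionyloxazolidin-2-one; 5 3,4,5-trimethoxybenzaldehyde
Product: 8 (R)-4-benzyl-3-[(2S,3R)-3-hydroxy-2-methyl-3-(3,4,5-trimethoxyphenyl)propanoyl]oxazolidin-2-one, via chloromagnesium Z-enolate 6 (not isolated), via trimethylsilyl ether 7 (not isolated)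
Conditions: 5 (1.2 equiv), MgCl2 (0.2 equiv), Et3N (2 equiv), TMSCl (1.5 equiv), EtOAc, 23 °C, 24 h; then TFA (cat.), MeOH, 23 °C
Reagents that add atoms: 3,4,5-trimethoxybenzaldehyde 5, COc1cc(C=O)cc(OC)c1OC; chlorotrimethylsilane, C[Si](C)(C)Cl (its silyl group stays only in 7); MgCl2, [Mg+2].[Cl-].[Cl-] (only in 6)
Why: Evans MgCl2-catalysed direct anti-aldol reaction: soft enolisation gives the chelated Z-enolate 6 whose benzyl group blocks one face, the non-enolisable aldehyde 5 adds to the open face through a boat-like transition state and so sets C2 (S) and C3 (R) of the acyl chain in the anti relationship (C2 and C1 of the target), while TMSCl traps the adduct as 7, frees MgCl2 and shuts off retro-aldol; minor diastereomers are removed by chromatography or crystallisation.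

Step 3
Reactants: 8 (R)-4-benzyl-3-[(2S,3R)-3-hydroxy-2-methyl-3-(3,4,5-trimethoxyphenyl)propanoyl]oxazolidin-2-one
Product: 9 (2S,3R)-3-hydroxy-N-methoxy-N,2-dimethyl-3-(3,4,5-trimethoxyphenyl)propanamide
Conditions: MeNH(OMe)·HCl (3 equiv), AlMe3 (3 equiv), CH2Cl2, 0 °C; then 8, −10 → 0 °C; aq. potassium sodium tartrate
Reagents that add atoms: N,O-dimethylhydroxylamine hydrochloride, CNOC.Cl
Why: Weinreb aminolysis (transamidation with an aluminium amide): the free β-hydroxyl binds aluminium and steers the nucleophile to the exocyclic imide carbonyl, so the auxiliary is expelled and recovered and no stereocenter is touched.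

Step 4
Reactants: 9 (2S,3R)-3-hydroxy-N-methoxy-N,2-dimethyl-3-(3,4,5-trimethoxyphenyl)propanamide
Product: 10 (2S,3R)-N-methoxy-N,2-dimethyl-3-(triethylsilyloxy)-3-(3,4,5-trimethoxyphenyl)propanamide
Conditions: TESCl (1.3 equiv), imidazole (2.5 equiv), DMF, 0 → 23 °C
Reagents that add atoms: chlorotriethylsilane, CC[Si](Cl)(CC)CC
Why: Routine silyl ether formation; the TES group keeps the benzylic oxygen from becoming a magnesium alkoxide in step 5 (retro-aldol risk) and can later be removed under near-neutral conditions.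

Step 5
Reactants: 10 (2S,3R)-N-methoxy-N,2-dimethyl-3-(triethylsilyloxy)-3-(3,4,5-trimethoxyphenyl)propanamide; 11 methylmagnesium bromide
Product: 13 (3S,4R)-3-methyl-4-(triethylsilyloxy)-4-(3,4,5-trimethoxyphenyl)butan-2-one, via bromomagnesium hemiaminal chelate 12 (not isolated)
Conditions: MeMgBr (2.5 equiv), THF, 0 °C; aq. NH4Cl
Reagents that add atoms: methylmagnesium bromide 11, C[Mg]Br
Why: Weinreb ketone synthesis: the five-membered chelate 12 survives until the quench, which rules out double addition and keeps the α-stereocenter away from free base, so C2 is not epimerised.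

Step 6
Reactants: 13 (3S,4R)-3-methyl-4-(triethylsilyloxy)-4-(3,4,5-trimethoxyphenyl)butan-2-one
Product: 14 (3S,4R)-4-hydroxy-3-methyl-4-(3,4,5-trimethoxyphenyl)butan-2-one
Conditions: HF·pyridine, pyridine, THF, 0 °C; aq. NaHCO3
Reagents that add atoms: none
Why: Fluoride-driven desilylation (strong Si–F bond) in a pyridine-buffered medium frees the aldol without the acid or base that would cause dehydration to the enone, epimerisation or retro-aldol.

Step 7
Reactants: 14 (3S,4R)-4-hydroxy-3-methyl-4-(3,4,5-trimethoxyphenyl)butan-2-one; 15 3,4-dimethoxybenzaldehyde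
Product: 17 (1R,2R,3S)-3-hydroxy-2-methyl-1-(3,4,5-trimethoxyphenyl)butyl 3,4-dimethoxybenzoate, via hemiacetal adduct 16 (not isolated)
Conditions: 15 (4 equiv, recrystallised), SmI2 (0.3 equiv, 0.1 M in THF), THF, −10 °C, dark; aq. NaHCO3
Reagents that add atoms: 3,4-dimethoxybenzaldehyde 15, COc1ccc(C=O)cc1OC
Why: Evans–Tishchenko reaction: the trivalent samarium species formed from SmI2 and 15 binds the hemiacetal 16 and the ketone oxygen in a chair-like bicyclic transition state, the hemiacetal C–H is delivered intramolecularly to one ketone face to set C3 (S) 1,3-anti to C1, and the acyl group necessarily ends up on the C1 oxygen, all atoms of 14 and 15 being kept in 17.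

**Compound list**
1 | (R)-4-benzyloxazolidin-2-one | O=C1N[C@H](Cc2ccccc2)CO1 | starting material
2 | propionyl chloride | CCC(=O)Cl | starting material
3 | lithium salt of (R)-4-benzyloxazolidin-2-one (N-lithiated) | O=C1N([Li])[C@H](Cc2ccccc2)CO1 | intermediate
4 | (R)-4-benzyl-3-propionyloxazolidin-2-one | CCC(=O)N1[C@H](Cc2ccccc2)COC1=O | intermediate
5 | 3,4,5-trimethoxybenzaldehyde | COc1cc(C=O)cc(OC)c1OC | starting material
6 | chloromagnesium (Z)-enolate of 4 | C/C=C(\O[Mg]Cl)N1[C@H](Cc2ccccc2)COC1=O | intermediate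
7 | (R)-4-benzyl-3-[(2S,3R)-2-methyl-3-(trimethylsilyloxy)-3-(3,4,5-trimethoxyphenyl)propanoyl]oxazolidin-2-one | C[Si](C)(C)O[C@@H](c1cc(OC)c(OC)c(OC)c1)[C@H](C)C(=O)N1[C@H](Cc2ccccc2)COC1=O | intermediate
8 | (R)-4-benzyl-3-[(2S,3R)-3-hydroxy-2-methyl-3-(3,4,5-trimethoxyphenyl)propanoyl]oxazolidin-2-one | O[C@@H](c1cc(OC)c(OC)c(OC)c1)[C@H](C)C(=O)N1[C@H](Cc2ccccc2)COC1=O | intermediate
9 | (2S,3R)-3-hydroxy-N-methoxy-N,2-dimethyl-3-(3,4,5-trimethoxyphenyl)propanamide | O[C@@H](c1cc(OC)c(OC)c(OC)c1)[C@H](C)C(=O)N(C)OC | intermediate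
10 | (2S,3R)-N-methoxy-N,2-dimethyl-3-(triethylsilyloxy)-3-(3,4,5-trimethoxyphenyl)propanamide | CC[Si](CC)(CC)O[C@@H](c1cc(OC)c(OC)c(OC)c1)[C@H](C)C(=O)N(C)OC | intermediate
11 | methylmagnesium bromide | C[Mg]Br | starting material
12 | bromomagnesium hemiaminal chelate from 10 and 11 (new tetrahedral carbon not defined) | CC[Si](CC)(CC)O[C@@H](c1cc(OC)c(OC)c(OC)c1)[C@H](C)C(C)(O[Mg]Br)N(C)OC | intermediate
13 | (3S,4R)-3-methyl-4-(triethylsilyloxy)-4-(3,4,5-trimethoxyphenyl)butan-2-one | CC[Si](CC)(CC)O[C@@H](c1cc(OC)c(OC)c(OC)c1)[C@H](C)C(C)=O | intermediate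
14 | (3S,4R)-4-hydroxy-3-methyl-4-(3,4,5-trimethoxyphenyl)butan-2-one | O[C@@H](c1cc(OC)c(OC)c(OC)c1)[C@H](C)C(C)=O | intermediate
15 | 3,4-dimethoxybenzaldehyde (veratraldehyde) | COc1ccc(C=O)cc1OC | starting material
16 | (3S,4R)-4-[(3,4-dimethoxyphenyl)(hydroxy)methoxy]-3-methyl-4-(3,4,5-trimethoxyphenyl)butan-2-one (hemiacetal, samarium-bound in the flask, acetal carbon not defined) | COc1ccc(C(O)O[C@@H](c2cc(OC)c(OC)c(OC)c2)[C@H](C)C(C)=O)cc1OC | intermediate
17 | (1R,2R,3S)-3-hydroxy-2-methyl-1-(3,4,5-trimethoxyphenyl)butyl 3,4-dimethoxybenzoate | COc1ccc(C(=O)O[C@@H](c2cc(OC)c(OC)c(OC)c2)[C@H](C)[C@H](C)O)cc1OC | target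

**Totals**
Total step count: 7. Longest linear sequence: 7 steps (1 → 17).

**Three steps most likely to fail**

Step 7 (Evans–Tishchenko).
- The risk: the electron-rich aldehyde 15 forms the hemiacetal reluctantly. The benzylic aldol 14 can also undergo retro-aldol on trivalent samarium, which would lower conversion or scramble the aldehydes.
- The fallback sets out from 14 and comes back at 17.
- A hydroxyl-directed Saksena–Evans reduction (Me4NBH(OAc)3, MeCN/AcOH, −30 °C) delivers hydride intramolecularly from the C1–O-bound borohydride. It gives the 1,3-anti diol (1R,2R,3S)-2-methyl-1-(3,4,5-trimethoxyphenyl)butane-1,3-diol F1.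
- The less hindered methyl carbinol is then silylated selectively (TBSCl 1.05 equiv, imidazole, DMF, 0 °C). This gives (1R,2S,3S)-3-(tert-butyldimethylsilyloxy)-2-methyl-1-(3,4,5-trimethoxyphenyl)butan-1-ol F2.
- The benzylic hydroxyl is acylated with 3,4-dimethoxybenzoyl chloride, Et3N and DMAP in CH2Cl2. This gives (1R,2S,3S)-3-(tert-butyldimethylsilyloxy)-2-methyl-1-(3,4,5-trimethoxyphenyl)butyl 3,4-dimethoxybenzoate F3.
- HF·pyridine in THF removes the silyl group without base, so no 1,3-acyl shift occurs, and 17 is obtained.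

Step 2 (anti-aldol).
- The risk: aldehyde 5 is electronically close to benzaldehyde, so the diastereomer ratio may be only about 10:1 and conversion may be slow.
- The fallback sets out from 5 and comes back at 13, bypassing steps 1–5.
- It uses a Brown asymmetric crotylboration. (E)-Crotyldiisopinocampheylborane is made from trans-2-butene, n-BuLi/KOt-Bu, (+)-Ipc2BOMe (from (−)-α-pinene) and BF3·OEt2 in THF at −78 °C. It adds to 5 through a closed chair transition state.
- After NaOH/H2O2 work-up this gives the anti homoallylic alcohol (1R,2R)-2-methyl-1-(3,4,5-trimethoxyphenyl)but-3-en-1-ol F4.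
- TESCl and imidazole give triethyl{[(1R,2R)-2-methyl-1-(3,4,5-trimethoxyphenyl)but-3-en-1-yl]oxy}silane F5.
- A Tsuji–Wacker oxidation under weakly acidic conditions (PdCl2 cat., Cu(OAc)2, O2, DMA/H2O) turns the terminal alkene into the methyl ketone 13.

Step 3 (aluminium amide aminolysis).
- The risk: the aluminium alkoxide of the benzylic aldol may undergo retro-aldol, or the oxazolidinone ring may be opened instead of the exocyclic carbonyl.
- The fallback sets out from 8 and comes back at 9.
- Hydroperoxide hydrolysis (LiOH, H2O2, THF/H2O, 0 °C, then Na2SO3) cleaves only the exocyclic carbonyl. It gives (2S,3R)-3-hydroxy-2-methyl-3-(3,4,5-trimethoxyphenyl)propanoic acid F6.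
- F6 is coupled with MeNH(OMe)·HCl using EDC·HCl, HOBt and i-Pr2NEt in CH2Cl2 to give 9.

**Further compounds**
F1 | step 7 | (1R,2R,3S)-2-methyl-1-(3,4,5-trimethoxyphenyl)butane-1,3-diol | O[C@@H](c1cc(OC)c(OC)c(OC)c1)[C@H](C)[C@H](C)O
F2 | step 7 | (1R,2S,3S)-3-(tert-butyldimethylsilyloxy)-2-methyl-1-(3,4,5-trimethoxyphenyl)butan-1-ol | O[C@@H](c1cc(OC)c(OC)c(OC)c1)[C@H](C)[C@H](C)O[Si](C)(C)C(C)(C)C
F3 | step 7 | (1R,2S,3S)-3-(tert-butyldimethylsilyloxy)-2-methyl-1-(3,4,5-trimethoxyphenyl)butyl 3,4-dimethoxybenzoate | COc1ccc(C(=O)O[C@@H](c2cc(OC)c(OC)c(OC)c2)[C@H](C)[C@H](C)O[Si](C)(C)C(C)(C)C)cc1OC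
F4 | step 2 | (1R,2R)-2-methyl-1-(3,4,5-trimethoxyphenyl)but-3-en-1-ol | O[C@@H](c1cc(OC)c(OC)c(OC)c1)[C@H](C)C=C
F5 | step 2 | triethyl{[(1R,2R)-2-methyl-1-(3,4,5-trimethoxyphenyl)but-3-en-1-yl]oxy}silane | CC[Si](CC)(CC)O[C@@H](c1cc(OC)c(OC)c(OC)c1)[C@H](C)C=C
F6 | step 3 | (2S,3R)-3-hydroxy-2-methyl-3-(3,4,5-trimethoxyphenyl)propanoic acid | O[C@@H](c1cc(OC)c(OC)c(OC)c1)[C@H](C)C(=O)O
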